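0.0280 h⁻¹ opened the meeting on the red and green flasks: this is Wednesday's late gain of monomer in chains per hour, divided by the mean free monomer over the same readings.

the same everywhere: free monomer 0.30 M; impurity 7.3 mM
- Wednesday's: transfer agent 9 mM; initiator 18 mM; run made earlier
- Monday's: transfer agent 9 mM; initiator 28 mM; run made earlier
- Thursday's: transfer agent 9 mM; initiator 32 mM; run made earlier
- red: transfer agent 9.00 mM; initiator 45 mM; time 15 h
- green: transfer agent 9.00 mM; initiator 15 mM; time 15 h

- Wednesday's (time / h: monomer in chains / %, free monomer / %): 1.33: 3, 86; 4.00: 12, 71; 6.00: 15, 66; 10.0: 23, 60
- Monday's (time / h: monomer in chains / %, free monomer / %): 2.50: 14, 68; 5.00: 22, 59; 8.00: 28, 48; 10.0: 32, 43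
- Thursday's (time / h: monomer in chains / %, free monomer / %): 1.33: 16, 79; 4.00: 25, 62; 6.00: 27, 56; 10.0: 40, 45

(standard deviation of a reading: 2 percentage points)

- what may be going on: initiator + impurity -> spent initiator; free monomer + living end -> monomer in chains + living end; living end + transfer agent -> dead chain; free monomer + initiator -> living end + monomer in chains; free monomer <-> dormant form
- a reading of free monomer is of its free form alone

- which of these there is most of at the end, counted by the free monomer in it, red (monomer in chains / free monomer)
- which of these there is most of at the end, counted by the free monomer in it, green (monomer in chains / free monomer)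
- the largest of these amounts at the end, in percent of the free monomer charged, red
- the largest of these amounts at the end, in percent of the free monomer charged, green

The forecaster argued that after the impurity, transfer agent “kills ends one for one”, and put red at monomer in chains, 70%, and green at free monomer, 62%.

I answered with the same figure for Monday's run, 0.0432 h⁻¹, and Thursday's, 0.0467 h⁻¹. Wednesday's over Thursday's is 0.600; the charges of initiator stand at 0.562, the survivors by subtraction at 0.108.

So I proposed as zero of the scale the plain case where each charged initiator counts alike: one monomer into a chain at the start, one growing end after. The three runs average 1.52 L mol⁻¹ h⁻¹, which I called the growth constant per charged initiator, the late specific gain divided by the initiator charged.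

Free monomer averaged 72.1% of the unchained part at the last readings. The unchained part then decays pseudo-first-order, with the product of constant, share and charge as its rate constant. My reckoning gives red 59.4% in chains, and green 25.7% in chains with 53.5% free. My reckoning has the same leaders as the forecast, but my figures are lower.

The flask gives red monomer in chains at 62.0%, and green free monomer at 55.4%, with 24.3% in chains.

    initiator + impurity → spent initiator (k = 180 L mol⁻¹ h⁻¹)
    free monomer + living end → monomer in chains + living end, rate k2*[living end]*[free monomer] (k = 2.20 L mol⁻¹ h⁻¹)
    living end + transfer agent → dead chain (kL = 2.60 L mol⁻¹ h⁻¹)
    free monomer + initiator → living end + monomer in chains (k = 9.00 L mol⁻¹ h⁻¹)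
    free monomer ⇌ dormant form (K = 0.350, k = 0.0920 h⁻¹)

In green, the step that kills ends halves transfer agent in 32 h at the asked time, longer than the run's 15 h. Green ends with more living end than dead chain, 0.00831 M against 0.00275 M. On the neighbour, green with 0.037 M of initiator, the constant gives 52.3% in chains and 34.4% free. The computed flask holds 53.8% in chains and 32.8% free, with monomer in chains the larger.

The readings are simulated for an exercise, noise included.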